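## Structural features

The target is a C30 tetracycle built from two bicycles joined by an ethylene bridge. The western half is a trans-fused perhydro-1-benzoxepine: an oxepane (O1, C2–C5, C5a, C9a) fused to a cyclohexane (C5a–C9a). The eastern half is a cis-fused perhydroazulene whose seven-membered ring carries a trisubstituted 6,7-epoxide. The bridge runs from C6 of the benzoxepine to C5 of the azulene.

In the west, C9a, the quaternary C5a (angular methyl), C6 and the tertiary carbinol C7 are contiguous, and C3 stands alone beside the gem-dimethyl carbon C2. In the east, C1 (tertiary carbinol), C8a and C3a are contiguous, and the triad C5/C6/C7 lies beyond the gem-dimethyl carbon C4.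

The fragile groups are the epoxide (acid would let the C1 hydroxyl attack C7 in a 5-exo sense), the two tertiary alcohols and the tertiary alkyl ether O1–C2. The real difficulties are three:
- the seven-membered ether whose oxygen sits between a gem-dimethyl carbon and a ring-fusion carbon next to a quaternary centre;
- the epoxide, which lies on the same face as the C5 side chain, the more hindered (concave) face of the cis-fused bicycle;
- the union of two hindered halves through an sp3 linker.

The key step uses the fact that O1 is flanked by C2 and C9a, with the carbinol C3 next to C2. C3–C4 can therefore be a latent alkene, and a 2-methylbut-3-en-2-yl ether on the C9a oxygen plus an allyl group on C5a already hold every atom of the oxepane.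

## Logic of the disconnections

**43 ⇒ 41 (via 42).** The C7–CH3 bond and the two O–Si bonds are cut. The axial C5a methyl blocks axial attack on the C7 ketone, so a methyl nucleophile should enter equatorially and give the axial hydroxyl. The forward step needs a non-basic methyl source that leaves the epoxide alone.

**41 ⇒ 38 (via 40, 39).** The C7–O and C6–H bonds are cut back to the C6=C7 alkene. Syn addition of H–B anti to the C5a methyl sets C6 with the side chain equatorial. The borane must spare the epoxide.

**38 ⇒ 18 + 36 (via 37).** The C6–CH2 bond is cut between an sp2 and an sp3 carbon, dividing the molecule into two halves of similar size. The enol triflate is regiodefined because C5a is quaternary. The coupling must tolerate a hindered triflate, an epoxide and two silyl ethers.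

**18 ⇒ 13 (via 17, 16, 15, 14).** The C3–O bond is cut and C6 is re-masked. The C3 hydroxyl is traced to epoxide 14, which hydride opens only at C4, away from the gem-dimethyl carbon. The epoxidation must occur anti to the C5a methyl.

**13 ⇒ 12 (key step).** The C3=C4 bond is cut. This removes the seven-membered ring and leaves a cyclohexane carrying two terminal alkenes, with no stereocentre at stake. Ring closure must beat oligomerisation.

**12 ⇒ 7 + 8 (via 11, 10, 9).** The O–C2 bond is cut. A tertiary ether cannot be made by SN2, so a cobalt-stabilised propargylic cation is used and the alkyne serves as a latent vinyl group. The hindered alcohol must act as nucleophile, the ketal must survive the Lewis acid, and the semihydrogenation must stop at the alkene.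

**7 ⇒ 3 ⇒ 1 + 2 (via 6, 5, 4).** The C5a–allyl bond is cut and the prochiral dione is desymmetrised. Correction to the obvious plan: direct mono-reduction of 3 puts the hydroxyl cis to the allyl group (as in 4), which is the wrong pair for a trans-fused oxepane. In 6 the quaternary carbon is the only stereocentre, so a catalyst-controlled reduction can then set C9a trans to the allyl group without an inversion at a neopentyl carbon.

**36 ⇒ 32 (via 35, 34, 33).** The two epoxide C–O bonds are cut. Direct epoxidation would attack the convex face, anti to the C5 chain. Iodolactonisation of 32 instead forces the oxygen onto the face of the chain, and base then closes the epoxide there.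

**32 ⇒ 31 ⇒ 30.** The C5–CH2 bond is cut as a [3,3] shift. The C7 carbinol transfers its configuration to C5, which lies next to the quaternary C4. The carbinol comes from a catalyst-controlled enone reduction.

**30 ⇒ 28 ⇒ 27 (via 29).** The C5=C6 unsaturation is removed and the C4–C5 bond is cut. A tertiary radical from the isopropenyl group adds to the enone methylene, forming the quaternary carbon and the seven-membered ring together. This demands a 7-endo closure and hydrogen-atom transfer that selects the electron-rich alkene.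

**27 ⇒ 25 ⇒ 24 ⇒ 22 ⇒ 21 (via 26, 23).** The C6–C7 bond (isopropenyl addition), the C8a–H bond (conjugate reduction on the face of the C1 hydroxyl) and the C7–C8 bond (one-carbon homologation with vinylogous epoxide opening) are cut. The C1–O bond comes from nucleophilic epoxidation anti to the isopropenyl group.

**21 ⇒ 20 ⇒ 19.** The C1=C8a bond is cut as an aldol condensation, and the keto aldehyde is traced to ozonolysis of the ring alkene of 19. The chiral pool supplies C3a.

## Other disconnections considered

Alternative 1: The cut is the C8a–C3a bond of the azulene's cyclopentane. In the forward sense Pd(OAc)2/PPh3 cycloisomerises an acyclic ynoate–ene to A1.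
- In its favour: it is catalytic and atom-economic; one step makes the cyclopentane with the tertiary carbinol carbon in place, an isopropenyl group as latent C4 and an exocyclic enoate for C8a–H and for chain growth.
- Against it here: C3a is set only by 1,3-induction from the carbinol; an enantioenriched tertiary propargylic alcohol is needed; the seven-membered ring, C5 and the epoxide remain to be built; the oxepane is not addressed.
- Comparison: it concerns the eastern half, so structurally it complements rather than replaces the oxepene closure. Mechanistically both are metal-catalysed isomerisation-type processes without by-products other than ethylene. It sets one stereocentre where the metathesis sets none, though with less certain control. On step economy it is the better: A1 should be reached in about three steps, whereas the limonene sequence here needs four to reach the comparable compound 24.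

Alternative 2: The cut is the C6–C7 bond (with the O–CH2 bond), closing the cyclohexane onto a preformed oxepane. A nitrile oxide made in situ adds to the vinyl group on C5a to give A2.
- In its favour: a concerted cycloaddition is dependable; it forms the carbocycle, a masked C7 ketone and the first linker carbon on C6 in one step, and fixes C6 relative to C5a.
- Against it here: the oxepane with its quaternary C5a must be made first without a cyclohexane template; facial control at C6 depends on the conformation of a seven-membered ring; N–O cleavage adds steps; the union then becomes an sp3–sp3 coupling at the CH2–O carbon.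
- Comparison: in bonds and stereocentres formed per step it is the better of the two key steps (two bonds and one stereocentre against one bond and none). In precursor accessibility and in the reliability of the later fragment union the chosen plan is stronger. Overall step count should be similar.

Alternative 3: The cuts are O1–C2 and C5a–C6 together. Me3SiOTf triggers an epoxide-opening cascade of an acyclic bis-epoxide ending on an allylsilane, giving A3.
- In its favour: both western rings, two bonds and the C5a/C6 pair arise in one operation; C3 and C9a come from asymmetric epoxidations; the C7 methylene and the pivalate are handles for the carbinol and the linker.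
- Against it here: cationic cascades of this kind are prone to competing exo openings, shifts and eliminations; the C6 configuration rests on one chair-like transition state; the linker must again be built by sp3 coupling.
- Comparison: it forms the same O1–C2 bond as the chosen route, but as a C–O bond under cationic conditions rather than as a consequence of a C=C closure. It is clearly the better in step economy. The chosen plan is the more predictable, because each stereocentre is set in a separate, well-understood step.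

Key step: step 9

Remark on the chemistry (assumption): yeast reduction of 3 is taken to follow its documented course, giving the (2S,3S) ketol with the hydroxyl cis to the allyl group; the azulene ring fusion is read from the SMILES as cis.

## Route

### Western half (steps 1–14)

Step 1
Reactants: 1 2-methylcyclohexane-1,3-dione; 2 allyl bromide
Product: 3 2-allyl-2-methylcyclohexane-1,3-dione
Conditions: NaOH (1 M aq.), rt → 50 °C
Reagents that add atoms: none
Why: C-alkylation of the stabilised 1,3-dicarbonyl enolate with an allylic halide; the product is achiral with a prochiral quaternary carbon.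

Step 2
Reactants: 3 2-allyl-2-methylcyclohexane-1,3-dione
Product: 4 (2S,3S)-2-allyl-3-hydroxy-2-methylcyclohexan-1-one
Conditions: baker's yeast, sucrose, H2O, 30 °C
Reagents that add atoms: none
Why: Enzymatic enantiotopic-group-selective ketone reduction, known for this dione; it fixes the quaternary carbon (future C5a) as S, and the minor C2 epimer is removed by chromatography.

Step 3
Reactants: 4 (2S,3S)-2-allyl-3-hydroxy-2-methylcyclohexan-1-one
Product: 5 (6S,7S)-6-allyl-6-methyl-1,4-dioxaspiro[4.5]decan-7-ol
Conditions: HOCH2CH2OH, PPTS (cat.), benzene, reflux (Dean–Stark)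
Reagents that add atoms: ethylene glycol (OCCO)
Why: Acid-catalysed ketalisation; it locks the desymmetrisation so that the carbinol can be oxidised without regenerating a symmetric dione.

Step 4
Reactants: 5 (6S,7S)-6-allyl-6-methyl-1,4-dioxaspiro[4.5]decan-7-ol
Product: 6 (S)-6-allyl-6-methyl-1,4-dioxaspiro[4.5]decan-7-one
Conditions: Dess–Martin periodinane, NaHCO3, CH2Cl2, rt
Reagents that add atoms: none
Why: Dess–Martin oxidation under buffered conditions that spare the ketal; the quaternary stereocentre cannot epimerise.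

Step 5
Reactants: 6 (S)-6-allyl-6-methyl-1,4-dioxaspiro[4.5]decan-7-one
Product: 7 (6S,7R)-6-allyl-6-methyl-1,4-dioxaspiro[4.5]decan-7-ol
Conditions: (S)-2-methyl-CBS-oxazaborolidine (20 mol %), catecholborane, toluene, −78 °C
Reagents that add atoms: none
Why: Corey–Bakshi–Shibata reduction; the quaternary carbon is the large flank and the ring CH2 the small one, so the (S)-catalyst should give the 7R carbinol with the hydroxyl trans to the allyl group. Catecholborane does not hydroborate the allyl group at this temperature.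

Step 6
Reactants: 8 2-methylbut-3-yn-2-ol
Product: 9 hexacarbonyldicobalt complex of 2-methylbut-3-yn-2-ol, Co2(CO)6(HC≡CC(CH3)2OH)
Conditions: Co2(CO)8, CH2Cl2, rt
Reagents that add atoms: octacarbonyldicobalt, Co2(CO)8 (O=C=[Co](=C=O)(=C=O)(=C=O)[Co](=C=O)(=C=O)(=C=O)=C=O)
Why: Alkyne complexation with loss of two CO ligands; it prepares the Nicholas cation precursor.

Step 7
Reactants: 7 (6S,7R)-6-allyl-6-methyl-1,4-dioxaspiro[4.5]decan-7-ol; 9 hexacarbonyldicobalt complex of 2-methylbut-3-yn-2-ol
Product: 11 (6S,7R)-6-allyl-6-methyl-7-[(2-methylbut-3-yn-2-yl)oxy]-1,4-dioxaspiro[4.5]decane, via dicobalt hexacarbonyl complex of the propargylic ether 10 (not isolated)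
Conditions: BF3·OEt2, CH2Cl2, −78 → −20 °C; then (NH4)2Ce(NO3)6, Et3N, acetone, −78 → 0 °C
Reagents that add atoms: none
Why: Nicholas etherification; the cobalt-stabilised tertiary propargylic cation is trapped by the hindered secondary alcohol with retention at C7, because the C–O bond of 7 is not broken. Oxidative decomplexation then frees the alkyne.

Step 8
Reactants: 11 (6S,7R)-6-allyl-6-methyl-7-[(2-methylbut-3-yn-2-yl)oxy]-1,4-dioxaspiro[4.5]decane
Product: 12 (6S,7R)-6-allyl-6-methyl-7-[(2-methylbut-3-en-2-yl)oxy]-1,4-dioxaspiro[4.5]decane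
Conditions: H2 (1 atm), Lindlar catalyst (Pd/CaCO3 poisoned with Pb), quinoline, EtOAc, rt
Reagents that add atoms: none
Why: Lindlar semihydrogenation; the terminal alkyne is reduced much faster than either terminal alkene, and the reaction is stopped after one equivalent of H2.

Step 9
Reactants: 12 (6S,7R)-6-allyl-6-methyl-7-[(2-methylbut-3-en-2-yl)oxy]-1,4-dioxaspiro[4.5]decane
Product: 13 (5aS,9aR)-2,2,5a-trimethyl-5,5a,7,8,9,9a-hexahydro-2H-spiro[1-benzoxepine-6,2'-[1,3]dioxolane]
Conditions: second-generation Grubbs catalyst (H2IMes)(PCy3)Cl2Ru=CHPh (5 mol %), CH2Cl2 (0.005 M), 40 °C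
Reagents that add atoms: none
Why: Ring-closing olefin metathesis by the Chauvin mechanism. The ruthenium benzylidene should exchange first with the unhindered allyl group, and the resulting alkylidene at C4 then undergoes intramolecular [2+2] addition to the vinyl group on the gem-dimethyl carbon; cycloreversion releases the C3=C4 alkene and a ruthenium methylidene. The closest known reaction type is metathesis closure of seven-membered cyclic ethers from allyl and 1,1-dimethylallyl partners. The oxepene closes through a metallacyclobutane spanning C3 and C4, and the ring alkene is necessarily cis. No stereocentre is formed. The selectivity needed is cyclisation over cross-metathesis; high dilution, the gem-dimethyl group and the trans-diequatorial placement of ether oxygen and allyl group on the chair (set in steps 2 and 5) all favour it. Loss of ethylene makes the closure irreversible, and the ketal and ether are inert to the catalyst.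

Step 10
Reactants: 13 (5aS,9aR)-2,2,5a-trimethyl-5,5a,7,8,9,9a-hexahydro-2H-spiro[1-benzoxepine-6,2'-[1,3]dioxolane]
Product: 14 (3R,4R,5aS,9aR)-3,4-epoxy-2,2,5a-trimethyloctahydro-2H-spiro[1-benzoxepine-6,2'-[1,3]dioxolane]
Conditions: mCPBA, NaHCO3, CH2Cl2, 0 °C
Reagents that add atoms: 3-chloroperoxybenzoic acid (O=C(OO)c1cccc(Cl)c1)
Why: Prilezhaev epoxidation; the axial C5a methyl lies over one face of C4, so the peracid should attack the opposite face, which is the face of the C9a hydrogen.

Step 11
Reactants: 14 (3R,4R,5aS,9aR)-3,4-epoxy-2,2,5a-trimethyloctahydro-2H-spiro[1-benzoxepine-6,2'-[1,3]dioxolane]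
Product: 15 (3R,5aS,9aR)-2,2,5a-trimethyloctahydro-2H-spiro[1-benzoxepine-6,2'-[1,3]dioxolan]-3-ol
Conditions: LiAlH4, THF, 0 → 50 °C
Reagents that add atoms: none
Why: SN2 hydride opening of the epoxide at C4, the carbon remote from the neopentyl-like C3; the C3–O bond and its configuration are kept.

Step 12
Reactants: 15 (3R,5aS,9aR)-2,2,5a-trimethyloctahydro-2H-spiro[1-benzoxepine-6,2'-[1,3]dioxolan]-3-ol
Product: 16 (3R,5aS,9aR)-3-hydroxy-2,2,5a-trimethyloctahydro-1-benzoxepin-6(2H)-one
Conditions: HCl (2 M aq.), THF, rt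
Reagents that add atoms: water (O)
Why: Acid hydrolysis of the dioxolane; the secondary alcohol and the tertiary ether tolerate dilute acid at room temperature.

Step 13
Reactants: 16 (3R,5aS,9aR)-3-hydroxy-2,2,5a-trimethyloctahydro-1-benzoxepin-6(2H)-one
Product: 17 (3R,5aS,9aR)-2,2,5a-trimethyl-3-(triethylsilyloxy)octahydro-1-benzoxepin-6(2H)-one
Conditions: TESOTf, 2,6-lutidine, CH2Cl2, −78 °C
Reagents that add atoms: triethylsilyl trifluoromethanesulfonate (CC[Si](CC)(CC)OS(=O)(=O)C(F)(F)F)
Why: Silylation of the hindered secondary alcohol; at −78 °C with lutidine the ketone is not enol-silylated.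

Step 14
Reactants: 17 (3R,5aS,9aR)-2,2,5a-trimethyl-3-(triethylsilyloxy)octahydro-1-benzoxepin-6(2H)-one
Product: 18 (3R,5aS,9aR)-2,2,5a-trimethyl-3-(triethylsilyloxy)-2,3,4,5,5a,8,9,9a-octahydro-1-benzoxepin-6-yl trifluoromethanesulfonate
Conditions: KHMDS, THF, −78 °C; PhNTf2, −78 → 0 °C
Reagents that add atoms: N-phenylbis(trifluoromethanesulfonimide) (FC(F)(F)S(=O)(=O)N(c1ccccc1)S(=O)(=O)C(F)(F)F)
Why: Enolate O-triflation; enolisation can occur only towards C7 because C5a is quaternary.

### Eastern half (steps 15–29)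

Step 15
Reactants: 19 (R)-(+)-limonene
Product: 20 (R)-3-isopropenyl-6-oxoheptanal
Conditions: O3 (1.0 equiv), CH2Cl2/MeOH, −78 °C; then Me2S
Reagents that add atoms: ozone ([O-][O+]=O)
Why: Ozonolysis with reductive work-up; the trisubstituted ring alkene is more electron-rich than the isopropenyl group and reacts first when one equivalent is used.

Step 16
Reactants: 20 (R)-3-isopropenyl-6-oxoheptanal
Product: 21 (S)-5-isopropenyl-2-methylcyclopent-1-ene-1-carbaldehyde
Conditions: piperidine, AcOH, benzene, 80 °C
Reagents that add atoms: none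
Why: Intramolecular aldol condensation through the aldehyde enamine onto the methyl ketone; this is the known ring contraction of limonene, and the stereocentre is untouched.

Step 17
Reactants: 21 (S)-5-isopropenyl-2-methylcyclopent-1-ene-1-carbaldehyde
Product: 22 5-methyl-2-isopropenyl-6-oxabicyclo[3.1.0]hexane-1-carbaldehyde with the oxirane oxygen trans to the isopropenyl group
Conditions: H2O2 (30 % aq.), NaOH, MeOH, 0 °C
Reagents that add atoms: hydrogen peroxide (OO)
Why: Weitz–Scheffer nucleophilic epoxidation of the enal; hydroperoxide should add to the ring face opposite the adjacent isopropenyl group, which sets the C1 oxygen of the azulene, and the isolated isopropenyl alkene is inert.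

Step 18
Reactants: 22 5-methyl-2-isopropenyl-6-oxabicyclo[3.1.0]hexane-1-carbaldehyde
Product: 24 (E/Z)-2-[(2R)-2-hydroxy-2-methyl-5-isopropenylcyclopentylidene]acetaldehyde (hydroxyl trans to isopropenyl), via methyl enol ether 23 (not isolated)
Conditions: Ph3P(CH2OMe)Cl, KOt-Bu, THF, 0 °C; then oxalic acid, THF/H2O, rt
Reagents that add atoms: (methoxymethyl)triphenylphosphonium chloride (COC[P+](c1ccccc1)(c1ccccc1)c1ccccc1.[Cl-]); water (O)
Why: Wittig methoxymethylenation followed by acid-triggered vinylogous epoxide opening; the enol ether oxygen pushes electrons through the alkene to break the C8a–O bond. The C1–O bond and its configuration are kept, and the alkene geometry is irrelevant to the next step.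

Step 19
Reactants: 24 (E/Z)-2-[(2R)-2-hydroxy-2-methyl-5-isopropenylcyclopentylidene]acetaldehyde
Product: 25 2-[(1R,2R,5R)-2-hydroxy-2-methyl-5-isopropenylcyclopentyl]acetaldehyde (CH2CHO cis to isopropenyl and methyl, trans to hydroxyl)
Conditions: Hantzsch ester, Bn2NH·CF3CO2H (20 mol %), THF, rt
Reagents that add atoms: none
Why: Iminium-catalysed transfer hydrogenation of the enal, which leaves the isopropenyl group alone; hydride should reach the ring carbon from the face of the hydroxyl and the C5 hydrogen, away from the methyl and isopropenyl groups, giving the all-cis carbon substituents.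

Step 20
Reactants: 25 2-[(1R,2R,5R)-2-hydroxy-2-methyl-5-isopropenylcyclopentyl]acetaldehyde
Product: 26 (1R,2R,3R)-2-(2-hydroxy-3-methylbut-3-enyl)-1-methyl-3-isopropenylcyclopentan-1-ol (carbinol epimers)
Conditions: CH2=C(CH3)MgBr (3 equiv), THF, −78 → 0 °C
Reagents that add atoms: isopropenylmagnesium bromide (CC(=C)[Mg]Br)
Why: Grignard addition to the aldehyde; one equivalent is consumed by the tertiary hydroxyl, and the new carbinol configuration is erased in the next step.

Step 21
Reactants: 26 (1R,2R,3R)-2-(2-hydroxy-3-methylbut-3-enyl)-1-methyl-3-isopropenylcyclopentan-1-ol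
Product: 27 1-[(1R,2R,5R)-2-hydroxy-2-methyl-5-isopropenylcyclopentyl]-3-methylbut-3-en-2-one
Conditions: MnO2, CH2Cl2, rt
Reagents that add atoms: none
Why: Selective oxidation of the allylic secondary alcohol; the tertiary alcohol cannot be oxidised, and the trans relationship prevents hemiketal formation.

Step 22
Reactants: 27 1-[(1R,2R,5R)-2-hydroxy-2-methyl-5-isopropenylcyclopentyl]-3-methylbut-3-en-2-one
Product: 28 (1R,3aR,8aR)-1-hydroxy-1,4,4,6-tetramethylperhydroazulen-7-one (cis-fused; C6 epimers)
Conditions: Fe(acac)3 (0.3 equiv), PhSiH3, EtOH/(CH2OH)2, 60 °C, 0.01 M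
Reagents that add atoms: none
Why: Hydrogen-atom-transfer-initiated radical conjugate addition (reductive olefin coupling); the iron hydride should deliver H to the CH2 of the electron-rich isopropenyl group, and the tertiary radical at C4 adds 7-endo to the enone methylene, creating the quaternary carbon and the seven-membered ring. The cis fusion is already fixed, and the C6 epimers converge in step 24.

Step 23
Reactants: 28 (1R,3aR,8aR)-1-hydroxy-1,4,4,6-tetramethylperhydroazulen-7-one
Product: 29 (1R,3aR,8aR)-1,4,4,6-tetramethyl-1,7-bis(triethylsilyloxy)-1,2,3,3a,4,5,8,8a-octahydroazulene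
Conditions: TESOTf, Et3N, CH2Cl2, 0 °C → rt
Reagents that add atoms: triethylsilyl trifluoromethanesulfonate (CC[Si](CC)(CC)OS(=O)(=O)C(F)(F)F)
Why: Enol silylation under equilibrating amine/ammonium triflate conditions should favour the more substituted C6=C7 enol ether, and the same reagent protects the tertiary alcohol; any C7=C8 isomer is removed after step 24.

Step 24
Reactants: 29 (1R,3aR,8aR)-1,4,4,6-tetramethyl-1,7-bis(triethylsilyloxy)-1,2,3,3a,4,5,8,8a-octahydroazulene
Product: 30 (1R,3aR,8aR)-1,4,4,6-tetramethyl-1-(triethylsilyloxy)-2,3,3a,4,8,8a-hexahydroazulen-7(1H)-one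
Conditions: Pd(OAc)2 (1.1 equiv), MeCN, rt
Reagents that add atoms: none
Why: Saegusa–Ito oxidation; the palladium enolate at C6 undergoes β-hydride elimination towards C5 to give the endocyclic 2-methyl enone.

Step 25
Reactants: 30 (1R,3aR,8aR)-1,4,4,6-tetramethyl-1-(triethylsilyloxy)-2,3,3a,4,8,8a-hexahydroazulen-7(1H)-one
Product: 31 (1R,3aR,7S,8aR)-1,4,4,6-tetramethyl-1-(triethylsilyloxy)-1,2,3,3a,4,7,8,8a-octahydroazulen-7-ol
Conditions: (R)-2-methyl-CBS-oxazaborolidine (20 mol %), catecholborane, toluene, −78 °C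
Reagents that add atoms: none
Why: Corey–Bakshi–Shibata 1,2-reduction with the α-methyl alkene carbon as the large flank; the (R)-catalyst should deliver hydride to the convex face (that of the ring-fusion hydrogens), placing the hydroxyl on the concave face.

Step 26
Reactants: 31 (1R,3aR,7S,8aR)-1,4,4,6-tetramethyl-1-(triethylsilyloxy)-1,2,3,3a,4,7,8,8a-octahydroazulen-7-ol
Product: 32 N,N-dimethyl-2-[(1R,3aR,5S,8aR)-1,4,4,6-tetramethyl-1-(triethylsilyloxy)-1,2,3,3a,4,5,8,8a-octahydroazulen-5-yl]acetamide
Conditions: CH3C(OMe)2NMe2, xylene, 140 °C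
Reagents that add atoms: N,N-dimethylacetamide dimethyl acetal (COC(C)(OC)N(C)C)
Why: Eschenmoser–Claisen rearrangement; the suprafacial [3,3] shift carries the acetamide carbon to C5 on the face that held the C7 oxygen and moves the alkene to C6=C7, under neutral conditions that spare the silyl ether.

Step 27
Reactants: 32 N,N-dimethyl-2-[(1R,3aR,5S,8aR)-1,4,4,6-tetramethyl-1-(triethylsilyloxy)-1,2,3,3a,4,5,8,8a-octahydroazulen-5-yl]acetamide
Product: 33 cis-fused γ-lactone of the C5 acetic acid chain onto C6–O bearing a C7 iodide trans to the lactone oxygen, with the (1R,3aR,8aR)-1,4,4,6-tetramethyl-1-(triethylsilyloxy)perhydroazulene core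
Conditions: I2, THF/H2O (pH 7 buffer), rt, dark
Reagents that add atoms: iodine (II); water (O)
Why: Iodolactonisation of a γ,δ-unsaturated amide; the amide oxygen attacks the tertiary C6 in a 5-exo sense from the face of the chain while iodine takes the convex face of C7, and the iminium lactone is hydrolysed in situ.

Step 28
Reactants: 33 iodolactone
Product: 35 2-[(1R,3aR,5R,6R,7S,8aR)-6,7-epoxy-1,4,4,6-tetramethyl-1-(triethylsilyloxy)perhydroazulen-5-yl]ethan-1-ol, via iodo diol 34 (not isolated)
Conditions: LiBH4, THF, 0 °C → rt; then K2CO3, MeOH, rt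
Reagents that add atoms: none
Why: Lactone reduction to the diol, then intramolecular Williamson closure; the C6 alkoxide displaces the anti C7 iodide with inversion, so the epoxide oxygen ends on the face of the C5 chain.

Step 29
Reactants: 35 2-[(1R,3aR,5R,6R,7S,8aR)-6,7-epoxy-1,4,4,6-tetramethyl-1-(triethylsilyloxy)perhydroazulen-5-yl]ethan-1-ol
Product: 36 (1R,3aR,5R,6R,7S,8aR)-6,7-epoxy-5-(2-iodoethyl)-1,4,4,6-tetramethyl-1-(triethylsilyloxy)perhydroazulene
Conditions: I2, PPh3, imidazole, CH2Cl2, 0 °C
Reagents that add atoms: iodine (II)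
Why: Appel-type iodination of the primary alcohol; the buffered, cold conditions should leave the hindered trisubstituted epoxide intact.

### Union and completion (steps 30–34)

Step 30
Reactants: 36 (1R,3aR,5R,6R,7S,8aR)-6,7-epoxy-5-(2-iodoethyl)-1,4,4,6-tetramethyl-1-(triethylsilyloxy)perhydroazulene; 18 (3R,5aS,9aR)-2,2,5a-trimethyl-3-(triethylsilyloxy)-2,3,4,5,5a,8,9,9a-octahydro-1-benzoxepin-6-yl trifluoromethanesulfonate
Product: 38 (3R,5aR,9aR)-6-{2-[(1R,3aR,5R,6R,7S,8aR)-6,7-epoxy-1,4,4,6-tetramethyl-1-(triethylsilyloxy)perhydroazulen-5-yl]ethyl}-2,2,5a-trimethyl-3-(triethylsilyloxy)-2,3,4,5,5a,8,9,9a-octahydro-1-benzoxepine, via lithium B-alkyl-B-methoxy-9-BBN borate 37 (not isolated)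
Conditions: t-BuLi, 9-methoxy-9-BBN, Et2O/THF, −78 °C → rt; then Pd(dppf)Cl2 (10 mol %), AsPh3, K3PO4 (3 M aq.), DMF, rt
Reagents that add atoms: none
Why: B-alkyl Suzuki–Miyaura coupling; iodine–lithium exchange and trapping by the borinate give the ate complex, which transfers its primary alkyl group to the palladium formed by oxidative addition of zerovalent palladium to the enol triflate. The epoxide cannot be reached by the carbanion because the chain lies on its own face.

Step 31
Reactants: 38 coupled C6=C7 alkene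
Product: 40 (3R,5aR,6R,7R,9aR)-6-{2-[(1R,3aR,5R,6R,7S,8aR)-6,7-epoxy-1,4,4,6-tetramethyl-1-(triethylsilyloxy)perhydroazulen-5-yl]ethyl}-2,2,5a-trimethyl-3-(triethylsilyloxy)decahydro-1-benzoxepin-7-ol, via C7 alkylborane 39 (not isolated)
Conditions: BH3·THF, THF, 0 °C → rt; then NaOH (3 M aq.), H2O2 (30 %), 0 °C
Reagents that add atoms: hydrogen peroxide (OO)
Why: Hydroboration–oxidation; boron adds to the less substituted C7 and hydrogen to C6, syn and on the face opposite the axial C5a methyl, so the side chain becomes equatorial. Uncatalysed borane reduces hindered epoxides only slowly.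

Step 32
Reactants: 40 C7 secondary alcohol
Product: 41 (3R,5aR,6R,9aR)-6-{2-[(1R,3aR,5R,6R,7S,8aR)-6,7-epoxy-1,4,4,6-tetramethyl-1-(triethylsilyloxy)perhydroazulen-5-yl]ethyl}-2,2,5a-trimethyl-3-(triethylsilyloxy)octahydro-1-benzoxepin-7(2H)-one
Conditions: Dess–Martin periodinane, NaHCO3, CH2Cl2, rt
Reagents that add atoms: none
Why: Neutral oxidation compatible with the epoxide and silyl ethers; the C6 centre already holds the thermodynamically preferred equatorial chain.

Step 33
Reactants: 41 C7 ketone
Product: 42 (3R,5aR,6R,7S,9aR)-6-{2-[(1R,3aR,5R,6R,7S,8aR)-6,7-epoxy-1,4,4,6-tetramethyl-1-(triethylsilyloxy)perhydroazulen-5-yl]ethyl}-2,2,5a,7-tetramethyl-3-(triethylsilyloxy)decahydro-1-benzoxepin-7-ol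
Conditions: CH3Li, CeCl3, THF, −78 °C
Reagents that add atoms: methyllithium ([Li]C)
Why: Organocerium 1,2-addition, which suppresses enolisation of the hindered ketone; the axial C5a methyl blocks axial approach, so methyl should enter equatorially and leave the axial 7S hydroxyl. The epoxide is inert at this temperature.

Step 34
Reactants: 42 bis(triethylsilyl) ether
Product: 43 (3R,5aR,6R,7S,9aR)-6-{2-[(1R,3aR,5R,6R,7S,8aR)-6,7-epoxy-1-hydroxy-1,4,4,6-tetramethylperhydroazulen-5-yl]ethyl}-2,2,5a,7-tetramethyldecahydro-1-benzoxepine-3,7-diol (CNP0216138.1)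
Conditions: Bu4NF, THF, rt → 45 °C
Reagents that add atoms: none
Why: Fluoride-induced cleavage of both triethylsilyl ethers under non-acidic conditions, so the epoxide is not exposed to acid and transannular opening is avoided.

## Compound list

1 | 2-methylcyclohexane-1,3-dione | CC1C(=O)CCCC1=O | starting material
2 | allyl bromide | C=CCBr | starting material
3 | 2-allyl-2-methylcyclohexane-1,3-dione | C=CCC1(C)C(=O)CCCC1=O | intermediate
4 | (2S,3S)-2-allyl-3-hydroxy-2-methylcyclohexan-1-one (OH cis to allyl) | O[C@H]1CCCC(=O)[C@@]1(C)CC=C | intermediate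
5 | (6S,7S)-6-allyl-6-methyl-1,4-dioxaspiro[4.5]decan-7-ol | O[C@H]1CCCC2(OCCO2)[C@@]1(C)CC=C | intermediate
6 | (S)-6-allyl-6-methyl-1,4-dioxaspiro[4.5]decan-7-one | O=C1CCCC2(OCCO2)[C@@]1(C)CC=C | intermediate
7 | (6S,7R)-6-allyl-6-methyl-1,4-dioxaspiro[4.5]decan-7-ol (OH trans to allyl) | O[C@@H]1CCCC2(OCCO2)[C@@]1(C)CC=C | intermediate
8 | 2-methylbut-3-yn-2-ol | CC(C)(O)C#C | starting material
9 | hexacarbonyldicobalt complex of 2-methylbut-3-yn-2-ol, Co2(CO)6(HC≡CC(CH3)2OH) | O=C=[Co]12(=C=O)(=C=O)[Co]3(=C=O)(=C=O)(=C=O)C1C23C(C)(C)O | intermediate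
10 | hexacarbonyldicobalt complex of propargylic ether 11 | O=C=[Co]12(=C=O)(=C=O)[Co]3(=C=O)(=C=O)(=C=O)C1C23C(C)(C)O[C@@H]1CCCC2(OCCO2)[C@@]1(C)CC=C | intermediate
11 | (6S,7R)-6-allyl-6-methyl-7-[(2-methylbut-3-yn-2-yl)oxy]-1,4-dioxaspiro[4.5]decane | C#CC(C)(C)O[C@@H]1CCCC2(OCCO2)[C@@]1(C)CC=C | intermediate
12 | (6S,7R)-6-allyl-6-methyl-7-[(2-methylbut-3-en-2-yl)oxy]-1,4-dioxaspiro[4.5]decane | C=CC(C)(C)O[C@@H]1CCCC2(OCCO2)[C@@]1(C)CC=C | intermediate
13 | (5aS,9aR)-2,2,5a-trimethyl-5,5a,7,8,9,9a-hexahydro-2H-spiro[1-benzoxepine-6,2'-[1,3]dioxolane] | CC1(C)O[C@@H]2CCCC3(OCCO3)[C@@]2(C)CC=C1 | intermediate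
14 | (3R,4R,5aS,9aR)-3,4-epoxy-2,2,5a-trimethyloctahydro-2H-spiro[1-benzoxepine-6,2'-[1,3]dioxolane] (oxirane anti to the 5a-methyl) | CC1(C)O[C@@H]2CCCC3(OCCO3)[C@@]2(C)C[C@H]2O[C@@H]12 | intermediate
15 | (3R,5aS,9aR)-2,2,5a-trimethyloctahydro-2H-spiro[1-benzoxepine-6,2'-[1,3]dioxolan]-3-ol | CC1(C)O[C@@H]2CCCC3(OCCO3)[C@@]2(C)CC[C@H]1O | intermediate
16 | (3R,5aS,9aR)-3-hydroxy-2,2,5a-trimethyloctahydro-1-benzoxepin-6(2H)-one | CC1(C)O[C@@H]2CCCC(=O)[C@@]2(C)CC[C@H]1O | intermediate
17 | (3R,5aS,9aR)-2,2,5a-trimethyl-3-(triethylsilyloxy)octahydro-1-benzoxepin-6(2H)-one | CC1(C)O[C@@H]2CCCC(=O)[C@@]2(C)CC[C@H]1O[Si](CC)(CC)CC | intermediate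
18 | (3R,5aS,9aR)-2,2,5a-trimethyl-3-(triethylsilyloxy)-2,3,4,5,5a,8,9,9a-octahydro-1-benzoxepin-6-yl trifluoromethanesulfonate | CC1(C)O[C@@H]2CCC=C(OS(=O)(=O)C(F)(F)F)[C@@]2(C)CC[C@H]1O[Si](CC)(CC)CC | intermediate
19 | (R)-(+)-limonene | CC1=CC[C@@H](CC1)C(C)=C | starting material
20 | (R)-3-isopropenyl-6-oxoheptanal | O=CC[C@@H](CCC(C)=O)C(C)=C | intermediate
21 | (S)-5-isopropenyl-2-methylcyclopent-1-ene-1-carbaldehyde | O=CC1=C(C)CC[C@H]1C(C)=C | intermediate
22 | 5-methyl-2-isopropenyl-6-oxabicyclo[3.1.0]hexane-1-carbaldehyde, oxirane oxygen trans to isopropenyl | O=C[C@@]12O[C@]1(C)CC[C@H]2C(C)=C | intermediate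
23 | 1-(2-methoxyvinyl)-5-methyl-2-isopropenyl-6-oxabicyclo[3.1.0]hexane (E/Z), configuration as 22 | COC=C[C@@]12O[C@]1(C)CC[C@H]2C(C)=C | intermediate
24 | (E/Z)-2-[(2R)-2-hydroxy-2-methyl-5-isopropenylcyclopentylidene]acetaldehyde, hydroxyl trans to isopropenyl | O=CC=C1[C@H](C(C)=C)CC[C@@]1(C)O | intermediate
25 | 2-[(1R,2R,5R)-2-hydroxy-2-methyl-5-isopropenylcyclopentyl]acetaldehyde | O=CC[C@@H]1[C@H](C(C)=C)CC[C@@]1(C)O | intermediate
26 | (1R,2R,3R)-2-(2-hydroxy-3-methylbut-3-enyl)-1-methyl-3-isopropenylcyclopentan-1-ol (side-chain carbinol epimers) | CC(=C)C(O)C[C@@H]1[C@H](C(C)=C)CC[C@@]1(C)O | intermediate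
27 | 1-[(1R,2R,5R)-2-hydroxy-2-methyl-5-isopropenylcyclopentyl]-3-methylbut-3-en-2-one | CC(=C)C(=O)C[C@@H]1[C@H](C(C)=C)CC[C@@]1(C)O | intermediate
28 | (1R,3aR,8aR)-1-hydroxy-1,4,4,6-tetramethylperhydroazulen-7-one (cis-fused, C6 epimers) | CC1CC(C)(C)[C@@H]2CC[C@@](C)(O)[C@@H]2CC1=O | intermediate
29 | (1R,3aR,8aR)-1,4,4,6-tetramethyl-1,7-bis(triethylsilyloxy)-1,2,3,3a,4,5,8,8a-octahydroazulene | CC1=C(O[Si](CC)(CC)CC)C[C@H]2[C@](C)(O[Si](CC)(CC)CC)CC[C@H]2C(C)(C)C1 | intermediate
30 | (1R,3aR,8aR)-1,4,4,6-tetramethyl-1-(triethylsilyloxy)-2,3,3a,4,8,8a-hexahydroazulen-7(1H)-one | CC1=CC(C)(C)[C@@H]2CC[C@@](C)(O[Si](CC)(CC)CC)[C@@H]2CC1=O | intermediate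
31 | (1R,3aR,7S,8aR)-1,4,4,6-tetramethyl-1-(triethylsilyloxy)-1,2,3,3a,4,7,8,8a-octahydroazulen-7-ol | CC1=CC(C)(C)[C@@H]2CC[C@@](C)(O[Si](CC)(CC)CC)[C@@H]2C[C@@H]1O | intermediate
32 | N,N-dimethyl-2-[(1R,3aR,5S,8aR)-1,4,4,6-tetramethyl-1-(triethylsilyloxy)-1,2,3,3a,4,5,8,8a-octahydroazulen-5-yl]acetamide | CN(C)C(=O)C[C@@H]1C(C)(C)[C@@H]2CC[C@@](C)(O[Si](CC)(CC)CC)[C@@H]2CC=C1C | intermediate
33 | iodolactone: γ-lactone from the C5 acetic acid chain to the C6 oxygen (cis-fused), C7 iodide trans to the lactone oxygen, (1R,3aR,8aR)-1,4,4,6-tetramethyl-1-(triethylsilyloxy)perhydroazulene core | O=C1C[C@@H]2C(C)(C)[C@@H]3CC[C@@](C)(O[Si](CC)(CC)CC)[C@@H]3C[C@@H](I)[C@]2(C)O1 | intermediate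
34 | 5-(2-hydroxyethyl)-7-iodo-1,4,4,6-tetramethyl-1-(triethylsilyloxy)perhydroazulen-6-ol, configuration as 33 | OCC[C@@H]1C(C)(C)[C@@H]2CC[C@@](C)(O[Si](CC)(CC)CC)[C@@H]2C[C@@H](I)[C@]1(C)O | intermediate
35 | 2-[(1R,3aR,5R,6R,7S,8aR)-6,7-epoxy-1,4,4,6-tetramethyl-1-(triethylsilyloxy)perhydroazulen-5-yl]ethan-1-ol | OCC[C@@H]1C(C)(C)[C@@H]2CC[C@@](C)(O[Si](CC)(CC)CC)[C@@H]2C[C@@H]2O[C@@]21C | intermediate
36 | (1R,3aR,5R,6R,7S,8aR)-6,7-epoxy-5-(2-iodoethyl)-1,4,4,6-tetramethyl-1-(triethylsilyloxy)perhydroazulene | ICC[C@@H]1C(C)(C)[C@@H]2CC[C@@](C)(O[Si](CC)(CC)CC)[C@@H]2C[C@@H]2O[C@@]21C | intermediate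
37 | lithium B-methoxy-B-[2-(azulenyl)ethyl]-9-borabicyclo[3.3.1]nonane ate complex of 36 | [Li+].CO[B-]1(CC[C@@H]2C(C)(C)[C@@H]3CC[C@@](C)(O[Si](CC)(CC)CC)[C@@H]3C[C@@H]3O[C@@]32C)C2CCCC1CCC2 | intermediate
38 | (3R,5aR,9aR)-6-{2-[(1R,3aR,5R,6R,7S,8aR)-6,7-epoxy-1,4,4,6-tetramethyl-1-(triethylsilyloxy)perhydroazulen-5-yl]ethyl}-2,2,5a-trimethyl-3-(triethylsilyloxy)-2,3,4,5,5a,8,9,9a-octahydro-1-benzoxepine | CC1(C)O[C@@H]2CCC=C(CC[C@@H]3C(C)(C)[C@@H]4CC[C@@](C)(O[Si](CC)(CC)CC)[C@@H]4C[C@@H]4O[C@@]43C)[C@@]2(C)CC[C@H]1O[Si](CC)(CC)CC | intermediate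
39 | C7 borane (BH2) adduct of 38, boron and C6–H syn, anti to the 5a-methyl | CC1(C)O[C@@H]2CC[C@@H](B)[C@H](CC[C@@H]3C(C)(C)[C@@H]4CC[C@@](C)(O[Si](CC)(CC)CC)[C@@H]4C[C@@H]4O[C@@]43C)[C@@]2(C)CC[C@H]1O[Si](CC)(CC)CC | intermediate
40 | (3R,5aR,6R,7R,9aR)-7-hydroxy analogue (secondary alcohol) of 38 after hydration | CC1(C)O[C@@H]2CC[C@@H](O)[C@H](CC[C@@H]3C(C)(C)[C@@H]4CC[C@@](C)(O[Si](CC)(CC)CC)[C@@H]4C[C@@H]4O[C@@]43C)[C@@]2(C)CC[C@H]1O[Si](CC)(CC)CC | intermediate
41 | (3R,5aR,6R,9aR)-C7 ketone, bis(triethylsilyl) ether | CC1(C)O[C@@H]2CCC(=O)[C@H](CC[C@@H]3C(C)(C)[C@@H]4CC[C@@](C)(O[Si](CC)(CC)CC)[C@@H]4C[C@@H]4O[C@@]43C)[C@@]2(C)CC[C@H]1O[Si](CC)(CC)CC | intermediate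
42 | 3-O,1'-O-bis(triethylsilyl) ether of the target | CC1(C)O[C@@H]2CC[C@](C)(O)[C@H](CC[C@@H]3C(C)(C)[C@@H]4CC[C@@](C)(O[Si](CC)(CC)CC)[C@@H]4C[C@@H]4O[C@@]43C)[C@@]2(C)CC[C@H]1O[Si](CC)(CC)CC | intermediate
43 | (3R,5aR,6R,7S,9aR)-6-{2-[(1R,3aR,5R,6R,7S,8aR)-6,7-epoxy-1-hydroxy-1,4,4,6-tetramethylperhydroazulen-5-yl]ethyl}-2,2,5a,7-tetramethyldecahydro-1-benzoxepine-3,7-diol (CNP0216138.1) | CC1(C)O[C@@H]2CC[C@](C)(O)[C@H](CC[C@@H]3C(C)(C)[C@@H]4CC[C@@](C)(O)[C@@H]4C[C@@H]4O[C@@]43C)[C@@]2(C)CC[C@H]1O | target

## Step count and least certain steps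

Total step count: 34 (western half 14 steps including the preparation of 9, eastern half 15 steps, union and completion 5 steps).
Longest linear sequence: 20 steps (19 → 43, steps 15–34).

**Step 9 (key step).** The likely failure is cross-metathesis through the unhindered allyl groups (dimerisation), or stalling because the alkylidene fails to engage the vinyl group beside the quaternary ether carbon; ruthenium hydrides could also isomerise the allyl group. The fallback sets out from 7 and returns at 15, making the O1–C2 bond by epoxide opening instead of closing C3=C4. Hydroboration–oxidation of the allyl group (9-BBN; NaBO3) gives (6S,7R)-6-(3-hydroxypropyl)-6-methyl-1,4-dioxaspiro[4.5]decan-7-ol F1. Selective oxidation of the primary alcohol (TEMPO, PhI(OAc)2) gives 3-[(6S,7R)-7-hydroxy-6-methyl-1,4-dioxaspiro[4.5]decan-6-yl]propanal F2. Wittig reaction with Ph3P=C(CH3)2 gives the homoprenyl alcohol (6S,7R)-6-methyl-6-(4-methylpent-3-enyl)-1,4-dioxaspiro[4.5]decan-7-ol F3. Shi epoxidation (D-fructose-derived ketone, KHSO5) gives the (R)-epoxide (6S,7R)-6-{2-[(2R)-3,3-dimethyloxiran-2-yl]ethyl}-6-methyl-1,4-dioxaspiro[4.5]decan-7-ol F4. Camphorsulfonic acid should then promote 7-endo opening at the tertiary epoxide carbon by the C7 hydroxyl to give 15.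

**Step 22.** The tertiary radical may be reduced (net hydrogenation of the isopropenyl group), or the enone may be reduced, before the slow 7-endo closure. The fallback sets out from 25 and returns at 30, building a six-membered ring first and then expanding it. A type 2 carbonyl-ene cyclisation (Me2AlCl, CH2Cl2, −78 °C) gives (1R,3aR,7aR)-1-methyl-4-methyleneperhydroindene-1,6-diol F5. Dess–Martin oxidation and DBU isomerisation give (1R,3aR,7aR)-1-hydroxy-1,4-dimethyl-1,2,3,3a,7,7a-hexahydroinden-6-one F6. Me2CuLi addition with Me3SiCl trapping gives the bis(trimethylsilyl) compound (1R,3aR,7aR)-1,4,4-trimethyl-1,6-bis(trimethylsilyloxy)-2,3,3a,4,7,7a-hexahydro-1H-indene F7, with the gem-dimethyl carbon in place. Cyclopropanation with CH3CHI2/Et2Zn gives the methylcyclopropyl silyl ether F8. FeCl3 in DMF followed by NaOAc/MeOH (Saegusa–Ito ring expansion) gives (1R,3aR,8aR)-1-hydroxy-1,4,4,6-tetramethyl-2,3,3a,4,8,8a-hexahydroazulen-7(1H)-one F9. TESOTf/2,6-lutidine converts F9 into 30.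

**Step 18.** The basic ylide may open or eliminate the epoxy aldehyde before olefination, or hydrolysis may give the homologated epoxy aldehyde instead of the vinylogous opening. The fallback sets out from 21 and returns at 24, introducing the C1 oxygen by cycloaddition instead of epoxidation. Methylenation (Ph3P=CH2) gives (S)-1-methyl-5-isopropenyl-2-vinylcyclopent-1-ene F10. Singlet oxygen (O2, tetraphenylporphyrin, hν) should add [4+2] to the diene anti to the isopropenyl group to give the bicyclic 3,6-dihydro-1,2-dioxine F11. Et3N (Kornblum–DeLaMare fragmentation) then gives 24.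

**Step 7.** BF3 may ionise the dioxolane, conversion of the hindered alcohol may be low, or the cation may eliminate to the enyne. The fallback sets out from 7 and returns at 11 without cobalt: copper-catalysed propargylic substitution with commercial 3-chloro-3-methylbut-1-yne (CuCl, DBU, MeCN, 0 °C) through a copper allenylidene makes the same ether under basic conditions (no new compound, F0).

**Step 31.** Borane may reduce the trisubstituted epoxide during the slow hydroboration of a hindered alkene, or add from the wrong face. The fallback sets out from 17 and returns at 41, placing the C7 oxygen before the union so that no borane is needed. Rubottom oxidation of 17 (LiHMDS, Me3SiCl; mCPBA) and silylation (TBSOTf, 2,6-lutidine) give the 7-(tert-butyldimethylsilyloxy) ketone F12. KHMDS/PhNTf2 gives the 7-silyloxy enol triflate F13. B-alkyl Suzuki coupling with 37 under the conditions of step 30 gives the tetrasubstituted silyl enol ether F14. Bu4NF buffered with AcOH at −20 °C cleaves only the enol ether and gives 41 after equilibration at C6.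

## Further compounds

F1 | step 9 | (6S,7R)-6-(3-hydroxypropyl)-6-methyl-1,4-dioxaspiro[4.5]decan-7-ol | O[C@@H]1CCCC2(OCCO2)[C@@]1(C)CCCO
F2 | step 9 | 3-[(6S,7R)-7-hydroxy-6-methyl-1,4-dioxaspiro[4.5]decan-6-yl]propanal | O[C@@H]1CCCC2(OCCO2)[C@@]1(C)CCC=O
F3 | step 9 | (6S,7R)-6-methyl-6-(4-methylpent-3-enyl)-1,4-dioxaspiro[4.5]decan-7-ol | O[C@@H]1CCCC2(OCCO2)[C@@]1(C)CCC=C(C)C
F4 | step 9 | (6S,7R)-6-{2-[(2R)-3,3-dimethyloxiran-2-yl]ethyl}-6-methyl-1,4-dioxaspiro[4.5]decan-7-ol | O[C@@H]1CCCC2(OCCO2)[C@@]1(C)CC[C@H]3OC3(C)C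
F5 | step 22 | (1R,3aR,7aR)-1-methyl-4-methyleneperhydroindene-1,6-diol (C6 epimers) | C=C1CC(O)C[C@@H]2[C@H]1CC[C@@]2(C)O
F6 | step 22 | (1R,3aR,7aR)-1-hydroxy-1,4-dimethyl-1,2,3,3a,7,7a-hexahydroinden-6-one | CC1=CC(=O)C[C@@H]2[C@H]1CC[C@@]2(C)O
F7 | step 22 | (1R,3aR,7aR)-1,4,4-trimethyl-1,6-bis(trimethylsilyloxy)-2,3,3a,4,7,7a-hexahydro-1H-indene | CC1(C)C=C(O[Si](C)(C)C)C[C@@H]2[C@H]1CC[C@@]2(C)O[Si](C)(C)C
F8 | step 22 | methylcyclopropane adduct of F7 across the enol ether double bond (cyclopropane epimers) | CC1C2C(C)(C)[C@@H]3CC[C@@](C)(O[Si](C)(C)C)[C@@H]3CC12O[Si](C)(C)C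
F9 | step 22 | (1R,3aR,8aR)-1-hydroxy-1,4,4,6-tetramethyl-2,3,3a,4,8,8a-hexahydroazulen-7(1H)-one | CC1=CC(C)(C)[C@@H]2CC[C@@](C)(O)[C@@H]2CC1=O
F10 | step 18 | (S)-1-methyl-5-isopropenyl-2-vinylcyclopent-1-ene | C=CC1=C(C)CC[C@H]1C(C)=C
F11 | step 18 | bicyclic 3,6-dihydro-1,2-dioxine from F10, peroxide oxygen on the methyl-bearing carbon trans to isopropenyl | CC(=C)[C@@H]1CC[C@@]2(C)OOCC=C12
F0 | step 7 | none | none
F12 | step 31 | (3R,5aS,9aR)-7-(tert-butyldimethylsilyloxy)-2,2,5a-trimethyl-3-(triethylsilyloxy)octahydro-1-benzoxepin-6(2H)-one (C7 epimers) | CC1(C)O[C@@H]2CCC(O[Si](C)(C)C(C)(C)C)C(=O)[C@@]2(C)CC[C@H]1O[Si](CC)(CC)CC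
F13 | step 31 | 7-(tert-butyldimethylsilyloxy) enol triflate derived from F12 | CC1(C)O[C@@H]2CCC(O[Si](C)(C)C(C)(C)C)=C(OS(=O)(=O)C(F)(F)F)[C@@]2(C)CC[C@H]1O[Si](CC)(CC)CC
F14 | step 31 | C7 tert-butyldimethylsilyl enol ether of 41 | CC1(C)O[C@@H]2CCC(O[Si](C)(C)C(C)(C)C)=C(CC[C@@H]3C(C)(C)[C@@H]4CC[C@@](C)(O[Si](CC)(CC)CC)[C@@H]4C[C@@H]4O[C@@]43C)[C@@]2(C)CC[C@H]1O[Si](CC)(CC)CC
A1 | alternative 1 | methyl 2-[2-methyl-5-isopropenyl-2-(triethylsilyloxy)cyclopentylidene]acetate (2-alkylidene-3-isopropenylcyclopentyl silyl ether) | COC(=O)/C=C1/[C@H](C(C)=C)CC[C@@]1(C)O[Si](CC)(CC)CC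
A2 | alternative 2 | isoxazoline-fused perhydrobenzoxepine tert-butyldimethylsilyl ether | CC1(C)O[C@@H]2CCC3=NOC[C@@H]3[C@@]2(C)CC[C@H]1O[Si](C)(C)C(C)(C)C
A3 | alternative 3 | 7-methylene perhydrobenzoxepin-3-ol with C6 pivaloyloxymethyl group | CC1(C)O[C@@H]2CCC(=C)[C@H](COC(=O)C(C)(C)C)[C@@]2(C)CC[C@H]1O
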